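The plan rests on assembling ring C of the naphthazarin half last, by a chromium carbene benzannulation. Ring C is para-dioxygenated at C1' and C4', and its C2'(Me)–C3'(aryl) edge maps onto an internal alkyne. Because ring D carries identical oxygens at C5' and C8', either orientation of the alkyne leads to the same quinone. One operation forges C1'–C2', C3'–C4' and C4'–C4a' and closes ring C, so the hindered C5–C3' bond never has to be made by aryl–aryl coupling. The precursors are the Fischer carbene complex derived from 1,4-dimethoxybenzene and a 1-arylpropyne whose aryl group is the permethylated hydroquinone form of the methoxy half (rings A and B).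

Key step: step 8

Numbering: methoxy half, ring A = C1(=O), C2(OMe), C3, C4(=O); ring B = C4a, C5 (biaryl), C6(Me), C7, C8(OH), C8a. Naphthazarin half, ring C = C1'(=O), C2'(Me), C3' (biaryl), C4'(=O); ring D = C4a', C5'(OH), C6', C7', C8'(OH), C8a'.

Assumption: the target SMILES defines no stereo element, so the tetra-ortho-substituted C5–C3' axis is left uncontrolled (racemate) and the naphthazarin half is treated as the drawn tautomer.

Step 1
Reactants: 1 2-bromo-6-methoxyphenol
Product: 2 2-bromo-6-methoxy-1,4-benzoquinone
Conditions: (KSO3)2NO (2.2 equiv), KH2PO4, H2O/acetone, 0 °C → rt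
Reagents that add atoms: potassium nitrosodisulfonate (Fremy's salt), [K+].[K+].[O]N(S(=O)(=O)[O-])S(=O)(=O)[O-]
Why: Teuber oxidation, in which the nitroxyl radical removes the phenolic hydrogen and a second equivalent bonds through oxygen to the free para carbon, after which loss of imidodisulfonate gives the para-quinone of this 2,6-disubstituted phenol.

Step 2
Reactants: 3 methyl 3-methylbut-2-enoate
Product: 5 1-methoxy-3-methyl-1-(trimethylsilyloxy)buta-1,3-diene, via lithium dienolate 4 (not isolated)
Conditions: LiN(i-Pr)2, THF, −78 °C; Me3SiCl, −78 °C → rt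
Reagents that add atoms: chlorotrimethylsilane, C[Si](C)(C)Cl
Why: Kinetic deprotonation of a γ-methyl group gives the cross-conjugated dienolate, which is silylated on oxygen (silyl ketene acetal formation) to give the vinylketene acetal.

Step 3
Reactants: 2 2-bromo-6-methoxy-1,4-benzoquinone; 5 1-methoxy-3-methyl-1-(trimethylsilyloxy)buta-1,3-diene
Product: 7 8-hydroxy-2-methoxy-6-methylnaphthalene-1,4-dione (3-methoxy-7-methyljuglone), via cycloadduct 6 (not isolated)
Conditions: 5 (1.3 equiv), CH2Cl2, −30 °C → rt; then 1 M HCl aq., THF, rt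
Reagents that add atoms: none
Why: Diels–Alder annulation of a vinylketene acetal with a bromoquinone, in which the nucleophilic CH2 terminus of 5 adds to the unsubstituted carbon of the bromoalkene (β to the carbonyl that the methoxy group does not deactivate) so that the ketal carbon bonds to the bromine-bearing carbon, and loss of HBr and methanol from 6 aromatises ring B at the quinone oxidation level without an oxidant, placing the hydroxyl peri to the carbonyl that flanks the methoxy group.

Step 4
Reactants: 7 8-hydroxy-2-methoxy-6-methylnaphthalene-1,4-dione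
Product: 9 1,2,4,8-tetramethoxy-6-methylnaphthalene, via naphthalenetriol 8 (not isolated)
Conditions: Na2S2O4, Bu4NBr (cat.), THF/H2O, rt, Ar; then KOH aq., Me2SO4, 0 °C → rt
Reagents that add atoms: dimethyl sulfate, COS(=O)(=O)OC
Why: Reductive methylation, in which dithionite first reduces the quinone (which also shields the vinylogous ester from base) and phase-transfer Williamson alkylation of the three phenoxides of 8 then fixes rings A and B as the tetramethyl ether.

Step 5
Reactants: 9 1,2,4,8-tetramethoxy-6-methylnaphthalene
Product: 10 1-bromo-4,5,6,8-tetramethoxy-2-methylnaphthalene (bromine at C5 in the numbering of the target)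
Conditions: NBS (1.0 equiv), MeCN, 0 °C, dark
Reagents that add atoms: N-bromosuccinimide, O=C1CCC(=O)N1Br
Why: Electrophilic aromatic bromination, expected at C5 because this α position lies para to the C8 methoxy group and ortho to the C6 methyl group, so its arenium ion has two resonance forms that keep ring A benzenoid, whereas C3 and C7 are β positions with only one such form.

Step 6
Reactants: 10 1-bromo-4,5,6,8-tetramethoxy-2-methylnaphthalene
Product: 11 4,5,6,8-tetramethoxy-2-methyl-1-(prop-1-ynyl)naphthalene
Conditions: MeC≡CMgBr (2 equiv), ZnCl2, THF, 0 °C → rt; then 10, Pd(OAc)2 (5 mol %), SPhos (10 mol %), THF, 60 °C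
Reagents that add atoms: prop-1-ynylmagnesium bromide, CC#C[Mg]Br
Why: Negishi alkynylation, in which a bulky electron-rich biarylphosphine lets zerovalent palladium insert into the hindered, electron-rich C5–Br bond and the alkynylzinc transmetallates rapidly, so the arylpropyne comes directly from the bromide.

Step 7
Reactants: 12 1,4-dimethoxybenzene; 13 chromium hexacarbonyl, Cr(CO)6
Product: 16 pentacarbonyl[(2,5-dimethoxyphenyl)(methoxy)methylidene]chromium, via 2,5-dimethoxyphenyllithium 14 (not isolated), via lithium acylchromate 15 (not isolated)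
Conditions: n-BuLi, TMEDA, Et2O, 0 °C → rt; Cr(CO)6, Et2O, 0 °C → rt; evaporate; Me3OBF4, CH2Cl2/H2O, 0 °C
Reagents that add atoms: trimethyloxonium tetrafluoroborate, C[O+](C)C.F[B-](F)(F)F
Why: Fischer carbene synthesis, in which directed ortho-lithiation gives 14, its addition to a CO ligand gives acylchromate 15, and O-methylation with the Meerwein salt gives the methoxycarbene complex.

Step 8
Reactants: 16 pentacarbonyl[(2,5-dimethoxyphenyl)(methoxy)methylidene]chromium; 11 4,5,6,8-tetramethoxy-2-methyl-1-(prop-1-ynyl)naphthalene
Product: 18 4,5,8-trimethoxy-3-methyl-2-(4,5,6,8-tetramethoxy-2-methylnaphthalen-1-yl)naphthalen-1-ol, via tricarbonylchromium naphthol complex 17 (not isolated)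
Conditions: 16 (1.5 equiv), THF (0.3 M), 55 °C, Ar, sealed tube; then air, EtOAc, rt
Reagents that add atoms: none
Why: Thermal loss of one CO from 16 opens a site on zerovalent chromium, the alkyne inserts into the Cr=C bond to give a vinylcarbene (C1'–C2'), CO insertion gives a chromium-bound vinylketene (C3'–C4'), and closure onto the only free ortho carbon of the dimethoxyphenyl group followed by enolisation gives the naphthol as its Cr(CO)3 complex 17, which air demetallates. The closest known reaction type is the Dötz benzannulation of aryl(methoxy)carbene chromium complexes with 1-arylpropynes and other internal alkynes. Ring C is closed by 6π electrocyclisation of the dienylketene (C4'–C4a'), a formal [3+2+1] assembly from the carbene carbon with its aryl ortho carbon, the two alkyne carbons and one CO. No stereocentre is formed, and the C5–C3' axis arises without control, which the racemic target allows. The step needs chemoselectivity for CO insertion and six-ring closure over indene, cyclobutenone or furan formation, which the methoxycarbene on chromium, the ethereal solvent, the moderate temperature and the high concentration favour. The orientation of insertion need not be controlled, because oxidation in step 9 gives the same quinone from either orientation.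

Step 9
Reactants: 18 4,5,8-trimethoxy-3-methyl-2-(4,5,6,8-tetramethoxy-2-methylnaphthalen-1-yl)naphthalen-1-ol
Product: 19 5-(5,8-dimethoxy-3-methyl-1,4-dioxo-1,4-dihydronaphthalen-2-yl)-2,8-dimethoxy-6-methylnaphthalene-1,4-dione
Conditions: 18 in MeCN added to (NH4)2Ce(NO3)6 (6 equiv), MeCN/H2O, 0 °C
Reagents that add atoms: water, O
Why: Oxidative demethylation with tetravalent cerium, in which the para-methoxynaphthol of ring C and the 1,4-dimethoxy pattern of ring A are each oxidised to the para-quinone with water supplying the new carbonyl oxygens, while ring D (deactivated once ring C is a quinone) and the C2 and C8 ethers are retained and addition of the substrate to excess oxidant suppresses oxidative dimerisation at C3.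

Step 10
Reactants: 19 5-(5,8-dimethoxy-3-methyl-1,4-dioxo-1,4-dihydronaphthalen-2-yl)-2,8-dimethoxy-6-methylnaphthalene-1,4-dione
Product: 20 8'-hydroxy-3-methoxy isodiospyrin (target)
Conditions: BCl3 (8 equiv), CH2Cl2, −78 °C → 0 °C; then H2O
Reagents that add atoms: none
Why: Chelation-controlled ether cleavage, in which BCl3 binds each peri methoxy oxygen (C8, C5', C8') together with its neighbouring quinone carbonyl in a six-membered chelate and chloride removes the methyl group, whereas the C2 methoxy group is a vinylogous ester whose only flanking carbonyl (C1) is already engaged by the C8 oxygen and should survive at low temperature.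

Compound list
1 | 2-bromo-6-methoxyphenol | COc1cccc(Br)c1O | starting material
2 | 2-bromo-6-methoxy-1,4-benzoquinone | COC1=CC(=O)C=C(Br)C1=O | intermediate
3 | methyl 3-methylbut-2-enoate | COC(=O)C=C(C)C | starting material
4 | lithium 1-methoxy-3-methylbuta-1,3-dien-1-olate | [Li+].COC([O-])=CC(C)=C | intermediate (not isolated)
5 | 1-methoxy-3-methyl-1-(trimethylsilyloxy)buta-1,3-diene (E/Z mixture, inconsequential) | COC(O[Si](C)(C)C)=CC(C)=C | intermediate
6 | 8a-bromo-2,8-dimethoxy-6-methyl-8-(trimethylsilyloxy)-4a,5,8,8a-tetrahydronaphthalene-1,4-dione (racemic, cis ring fusion, ketal carbon undefined) | COC1=CC(=O)[C@@H]2CC(C)=CC(OC)(O[Si](C)(C)C)[C@]2(Br)C1=O | intermediate (not isolated)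
7 | 8-hydroxy-2-methoxy-6-methylnaphthalene-1,4-dione | COC1=CC(=O)c2cc(C)cc(O)c2C1=O | intermediate
8 | 2-methoxy-6-methylnaphthalene-1,4,8-triol | COc1cc(O)c2cc(C)cc(O)c2c1O | intermediate (not isolated)
9 | 1,2,4,8-tetramethoxy-6-methylnaphthalene | COc1cc(OC)c2cc(C)cc(OC)c2c1OC | intermediate
10 | 1-bromo-4,5,6,8-tetramethoxy-2-methylnaphthalene | COc1cc(OC)c2c(Br)c(C)cc(OC)c2c1OC | intermediate
11 | 4,5,6,8-tetramethoxy-2-methyl-1-(prop-1-ynyl)naphthalene | CC#Cc1c(C)cc(OC)c2c(OC)c(OC)cc(OC)c12 | intermediate
12 | 1,4-dimethoxybenzene | COc1ccc(OC)cc1 | starting material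
13 | chromium hexacarbonyl, Cr(CO)6 | O=C=[Cr](=C=O)(=C=O)(=C=O)(=C=O)=C=O | starting material
14 | 2,5-dimethoxyphenyllithium | [Li]c1cc(OC)ccc1OC | intermediate (not isolated)
15 | lithium pentacarbonyl[(2,5-dimethoxyphenyl)(oxido)methylidene]chromate | [Li+].[O-]C(c1cc(OC)ccc1OC)=[Cr](=C=O)(=C=O)(=C=O)(=C=O)=C=O | intermediate (not isolated)
16 | pentacarbonyl[(2,5-dimethoxyphenyl)(methoxy)methylidene]chromium | COC(c1cc(OC)ccc1OC)=[Cr](=C=O)(=C=O)(=C=O)(=C=O)=C=O | intermediate
17 | tricarbonylchromium complex of naphthol 18 (Cr(CO)3 η6-bound to ring C; SMILES shows the two components) | COc1ccc(OC)c2c(OC)c(C)c(-c3c(C)cc(OC)c4c(OC)c(OC)cc(OC)c34)c(O)c12.O=C=[Cr](=C=O)=C=O | intermediate (not isolated)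
18 | 4,5,8-trimethoxy-3-methyl-2-(4,5,6,8-tetramethoxy-2-methylnaphthalen-1-yl)naphthalen-1-ol (racemic about the biaryl axis) | COc1ccc(OC)c2c(OC)c(C)c(-c3c(C)cc(OC)c4c(OC)c(OC)cc(OC)c34)c(O)c12 | intermediate
19 | 5-(5,8-dimethoxy-3-methyl-1,4-dioxo-1,4-dihydronaphthalen-2-yl)-2,8-dimethoxy-6-methylnaphthalene-1,4-dione | COC1=CC(=O)c2c(C3=C(C)C(=O)c4c(OC)ccc(OC)c4C3=O)c(C)cc(OC)c2C1=O | intermediate
20 | 8'-hydroxy-3-methoxy isodiospyrin | COC1=CC(=O)c2c(C3=C(C)C(=O)c4c(O)ccc(O)c4C3=O)c(C)cc(O)c2C1=O | target

Total step count: 10. Longest linear sequence: 8 steps (steps 1, 3, 4, 5, 6, 8, 9, 10).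

Steps most likely to fail

Step 8. The twisted, doubly ortho-substituted aryl group may slow alkyne insertion so far that the carbene complex decomposes first, or the vinylketene may close to a four-membered ring or the vinylcarbene to an indene instead of ring C. The fallback replaces the benzannulation by a late biaryl coupling; it sets out from bromide 10 and carbene complex 16 and returns at bisquinone 19. Complex 16 would be heated with propyne in THF to give 4,5,8-trimethoxy-2-methylnaphthalen-1-ol F1, which would be oxidised in the work-up with (NH4)2Ce(NO3)6 to 5,8-dimethoxy-2-methylnaphthalene-1,4-dione F2. Br2 and NaOAc in AcOH would convert this into 2-bromo-5,8-dimethoxy-3-methylnaphthalene-1,4-dione F3. Bromide 10 would be treated with n-BuLi and B(OMe)3, then aqueous acid, to give (4,5,6,8-tetramethoxy-2-methylnaphthalen-1-yl)boronic acid F4. Suzuki–Miyaura coupling of F3 and F4 (Pd(OAc)2, SPhos, K3PO4, toluene/H2O, 80 °C) would give 5,8-dimethoxy-2-methyl-3-(4,5,6,8-tetramethoxy-2-methylnaphthalen-1-yl)naphthalene-1,4-dione F5. Oxidation of its ring A with (NH4)2Ce(NO3)6 as in step 9 would give 19.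

Step 10. The vinylogous ester at C2 may be cleaved together with the peri ethers, or the second ether of ring D may resist cleavage once the first boron chelate has formed. The fallback gives up selectivity in the cleavage and restores the C2 ether afterwards; it sets out from 19 and returns at target 20. BBr3 in CH2Cl2 (−78 °C → rt) would cleave all four methyl ethers to give 2,8-dihydroxy-5-(5,8-dihydroxy-3-methyl-1,4-dioxo-1,4-dihydronaphthalen-2-yl)-6-methylnaphthalene-1,4-dione F6. Acid-catalysed methanolysis (HCl, MeOH, reflux) would then methylate only the acidic vinylogous carboxylic acid hydroxyl at C2, leaving the chelated peri phenols free, to give 20.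

Step 5. Bromine may attack C3 of the electron-rich trimethoxy ring A instead of C5, or a second bromination may follow. The fallback deactivates ring A before the halogenation; it sets out from juglone 7 and returns at bromide 10. MeI and Ag2O would methylate the peri hydroxyl to give 2,8-dimethoxy-6-methylnaphthalene-1,4-dione F7. Reductive acetylation (Zn, Ac2O, NaOAc) would give 2,8-dimethoxy-6-methylnaphthalene-1,4-diyl diacetate F8, in which only ring B remains strongly activated. NBS in MeCN would then give 5-bromo-2,8-dimethoxy-6-methylnaphthalene-1,4-diyl diacetate F9. Deacetylation and methylation in one pot (KOH, MeOH/THF, Na2S2O4 trace, Me2SO4, Ar) would give 10.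

Further compounds
F1 | step 8 | 4,5,8-trimethoxy-2-methylnaphthalen-1-ol | COc1ccc(OC)c2c(OC)cc(C)c(O)c12
F2 | step 8 | 5,8-dimethoxy-2-methylnaphthalene-1,4-dione | COc1ccc(OC)c2C(=O)C(C)=CC(=O)c12
F3 | step 8 | 2-bromo-5,8-dimethoxy-3-methylnaphthalene-1,4-dione | COc1ccc(OC)c2C(=O)C(C)=C(Br)C(=O)c12
F4 | step 8 | (4,5,6,8-tetramethoxy-2-methylnaphthalen-1-yl)boronic acid | COc1cc(OC)c2c(B(O)O)c(C)cc(OC)c2c1OC
F5 | step 8 | 5,8-dimethoxy-2-methyl-3-(4,5,6,8-tetramethoxy-2-methylnaphthalen-1-yl)naphthalene-1,4-dione | COc1ccc(OC)c2C(=O)C(C)=C(c3c(C)cc(OC)c4c(OC)c(OC)cc(OC)c34)C(=O)c12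
F6 | step 10 | 2,8-dihydroxy-5-(5,8-dihydroxy-3-methyl-1,4-dioxo-1,4-dihydronaphthalen-2-yl)-6-methylnaphthalene-1,4-dione | OC1=CC(=O)c2c(C3=C(C)C(=O)c4c(O)ccc(O)c4C3=O)c(C)cc(O)c2C1=O
F7 | step 5 | 2,8-dimethoxy-6-methylnaphthalene-1,4-dione | COC1=CC(=O)c2cc(C)cc(OC)c2C1=O
F8 | step 5 | 2,8-dimethoxy-6-methylnaphthalene-1,4-diyl diacetate | COc1cc(OC(C)=O)c2cc(C)cc(OC)c2c1OC(C)=O
F9 | step 5 | 5-bromo-2,8-dimethoxy-6-methylnaphthalene-1,4-diyl diacetate | COc1cc(OC(C)=O)c2c(Br)c(C)cc(OC)c2c1OC(C)=O
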